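**Retrosynthetic overview**

1. Target 16 ⇐ tri-O-benzyl ether 15 (hydrogenolysis last) ⇐ bis(triketo ester) 14 by a two-fold Claisen closure. Each arm is numbered C1 (ester carbon), C2 (CMe2), C3/C5/C7 (ketones), C4 (methine carrying the ring A CH2), C6 (methylene); in each arm C6 is acylated by C1.
2. Feature used: in rings B and C the gem-dimethyl carbon sits between two oxygen-bearing ring carbons, and the propanoyl-bearing ring carbon is next to one of them. A 2,2-dimethyl-3,5,7-trioxononanoate chain, whose quaternary C2 cannot enolise, therefore has only one six-membered fold, C6 onto C1.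
3. 14 ⇐ double C4-benzylation of β-diketo ester 11 by ring A dibromide 7. In 11, C7 is kept as a silyl-protected carbinol so that C4 is the only doubly activated carbon; desilylation and oxidation then release the C7 ketone. A nitrogen-containing diketone mask such as an isoxazole is avoided, because its ring-opened enaminone would condense with the C3 ketone to a 4-pyridone.
4. 7 ⇐ phloroglucinol (Friedel–Crafts butanoylation, double Duff formylation, O-benzylation, reduction, bromination); 11 ⇐ methyl (R)-3-hydroxypentanoate + methyl 2,2-dimethyl-3-oxobutanoate (crossed Claisen).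
5. Ring order: ring A is bought; rings B and C are closed together in step 11.

Key step: step 11

Assumption 1: the (R) centre at C7 of the arm is arbitrary and is oxidised away in step 10; one enantiomer of 8 is used only to limit the number of diastereomers of 12 and 13. The C4 methine centres of 12–14 are enolisable and undefined, and the target has no stereocentre.

Assumption 2: di- and triketones are drawn in their keto forms although they should exist largely as enols.

**Route**

Step 1
Reactants: 1 phloroglucinol; 2 butanoyl chloride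
Product: 3 1-(2,4,6-trihydroxyphenyl)butan-1-one
Conditions: AlCl3 (3.5 equiv), PhNO2, 0 → 60 °C; then ice, aq HCl
Reagents that add atoms: none
Why: Friedel–Crafts C-acylation of the very electron-rich ring should stop at the mono-ketone, because the AlCl3-chelated acyl group deactivates the ring towards a second acylation.

Step 2
Reactants: 3 1-(2,4,6-trihydroxyphenyl)butan-1-one
Product: 4 5-butanoyl-2,4,6-trihydroxybenzene-1,3-dicarbaldehyde
Conditions: hexamethylenetetramine (5 equiv), CF3CO2H, 100 °C; then 3 M aq HCl, 100 °C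
Reagents that add atoms: hexamethylenetetramine, C1N2CN3CN1CN(C2)C3 (the two formyl carbons); water, O (the two formyl oxygens)
Why: Duff formylation (aminomethylation by the protonated aminal, internal hydride transfer, hydrolysis) should formylate both remaining ring CH positions, as it does exhaustively on phloroglucinol itself even after earlier formyl groups are in place.

Step 3
Reactants: 4 5-butanoyl-2,4,6-trihydroxybenzene-1,3-dicarbaldehyde
Product: 5 2,4,6-tris(benzyloxy)-5-butanoylbenzene-1,3-dicarbaldehyde
Conditions: BnBr (4.5 equiv), K2CO3, Bu4NI (cat.), DMF, 70 °C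
Reagents that add atoms: benzyl bromide, BrCc1ccccc1
Why: Williamson O-alkylation; every ring carbon is substituted, so C-benzylation would require dearomatisation, and warm DMF should overcome the low nucleophilicity of the chelated phenoxides.

Step 4
Reactants: 5 2,4,6-tris(benzyloxy)-5-butanoylbenzene-1,3-dicarbaldehyde
Product: 6 1-[2,4,6-tris(benzyloxy)-3,5-bis(hydroxymethyl)phenyl]butan-1-one
Conditions: NaBH4 (1.0 equiv), EtOH/CH2Cl2 (3:7), −78 → −40 °C; aq NH4Cl
Reagents that add atoms: none
Why: Chemoselective borohydride reduction of the two aldehydes; the butanoyl ketone is less electrophilic and is shielded between two ortho benzyloxy groups, so it should survive at low temperature.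

Step 5
Reactants: 6 1-[2,4,6-tris(benzyloxy)-3,5-bis(hydroxymethyl)phenyl]butan-1-one
Product: 7 1-[2,4,6-tris(benzyloxy)-3,5-bis(bromomethyl)phenyl]butan-1-one
Conditions: CBr4, PPh3, CH2Cl2, 0 °C; used at once
Reagents that add atoms: carbon tetrabromide, BrC(Br)(Br)Br
Why: Appel bromination runs under neutral conditions that spare the benzyl ethers and the ketone, and the fully substituted ring cannot self-condense by Friedel–Crafts alkylation with the activated benzylic bromide.

Step 6
Reactants: 8 methyl (3R)-3-hydroxypentanoate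
Product: 9 methyl (3R)-3-[(tert-butyldimethylsilyl)oxy]pentanoate
Conditions: t-BuMe2SiCl, imidazole, DMF, 0 °C → rt
Reagents that add atoms: tert-butyldimethylsilyl chloride, CC(C)(C)[Si](C)(C)Cl
Why: Imidazole-mediated silylation of a secondary alcohol fixes the future C7 at the carbinol level; the stereocentre is not touched.

Step 7
Reactants: 9 methyl (3R)-3-[(tert-butyldimethylsilyl)oxy]pentanoate; 10 methyl 2,2-dimethyl-3-oxobutanoate
Product: 11 methyl (7R)-7-[(tert-butyldimethylsilyl)oxy]-2,2-dimethyl-3,5-dioxononanoate
Conditions: 10 (2.2 equiv), LiN(i-Pr)2 (2.2 equiv), THF, −78 °C; then 9 (1 equiv), −78 → 0 °C; aq NH4Cl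
Reagents that add atoms: none
Why: Crossed Claisen condensation; 10 has a single enolisable position (its acetyl CH3, C2 being quaternary), so one enolate forms and acylates on the unhindered ester of 9, and the β-diketone is at once deprotonated by the second equivalent of enolate, which protects it from further attack and leaves C7 untouched.

Step 8
Reactants: 7 1-[2,4,6-tris(benzyloxy)-3,5-bis(bromomethyl)phenyl]butan-1-one; 11 methyl (7R)-7-[(tert-butyldimethylsilyl)oxy]-2,2-dimethyl-3,5-dioxononanoate (2.6 equiv)
Product: 12 dimethyl 4,4'-{[2,4,6-tris(benzyloxy)-5-butanoyl-1,3-phenylene]bis(methylene)}bis[(7R)-7-(tert-butyldimethylsilyloxy)-2,2-dimethyl-3,5-dioxononanoate], C4 and C4' undefined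
Conditions: K2CO3, acetone, rt → 40 °C
Reagents that add atoms: none
Why: C-alkylation of a β-diketonate by a benzylic bromide; C4 is the only carbon of 11 between two carbonyl groups (C6 is α to one ketone only while C7 is a silyl ether), so carbonate base should form only the C3–C4–C5 enolate, and the two new C4 centres are formed without control because they later become sp2.

Step 9
Reactants: 12 the bis(silyl ether) from step 8
Product: 13 dimethyl 4,4'-{[2,4,6-tris(benzyloxy)-5-butanoyl-1,3-phenylene]bis(methylene)}bis[(7R)-7-hydroxy-2,2-dimethyl-3,5-dioxononanoate], C4 and C4' undefined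
Conditions: HF·pyridine, pyridine, THF, 0 °C → rt
Reagents that add atoms: none
Why: Fluoride cleavage of the two Si–O bonds, buffered with pyridine so that the freed δ-hydroxy β-diketones are not dehydrated to dihydropyranones; benzyl ethers, esters and ketones are inert.

Step 10
Reactants: 13 the bis(δ-hydroxy diketo ester) from step 9
Product: 14 dimethyl 4,4'-{[2,4,6-tris(benzyloxy)-5-butanoyl-1,3-phenylene]bis(methylene)}bis(2,2-dimethyl-3,5,7-trioxononanoate), C4 and C4' undefined
Conditions: Dess–Martin periodinane (2.4 equiv), NaHCO3, CH2Cl2, 0 °C → rt; crude 14 taken on without chromatography on acidic silica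
Reagents that add atoms: none
Why: Dess–Martin oxidation of a β-hydroxy ketone to a β-diketone under buffered conditions should give the 1,3,5-triketone arms without any cationic or nitrogen-bearing intermediate at C7 that could close onto the C3 carbonyl as a pyranone or pyridone; both C7 stereocentres disappear.

Step 11
Reactants: 14 the bis(triketo ester) from step 10
Product: 15 1-[2,4,6-tris(benzyloxy)-3,5-bis({2,4-dihydroxy-3,3-dimethyl-6-oxo-5-propanoylcyclohexa-1,4-dien-1-yl}methyl)phenyl]butan-1-one
Conditions: LiN(SiMe3)2 (4.4 equiv), THF, −78 → 45 °C; then cold 1 M aq HCl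
Reagents that add atoms: none
Why: Four equivalents of amide base remove the C4–H and one C6–H of each arm, and the C6 carbon of each C5–C6–C7 diketonate adds to the C1 ester carbonyl, whose tetrahedral intermediate expels methoxide; the methoxide then removes the new, very acidic ring C–H, so the product is held as a doubly deprotonated triketone until the acid quench. The closest known reaction is the biomimetic Claisen cyclisation of 3,5,7-triketo esters to acylphloroglucinols. Rings B and C each close in a 6-(enolexo)-exo-trig mode, C6 onto C1, with a Thorpe–Ingold assist from the gem-dimethyl carbon C2. No stereocentre is formed, and the two undefined C4 methine centres become sp2 ring carbons. The step needs C-acylation by C6 and nothing else: C2 is quaternary, so the ester cannot enolise and no aldol closure onto C7 exists, C4 could only form a four-membered ring, and O-acylation through the C5 enolate oxygen gives an enol lactone that the liberated LiOMe can reopen, whereas the C-acylated ring is not reopened. Cleavage of the quaternary β-keto ester at C3 should be held back because the C3 carbonyl is part of the C3–C4–C5 enolate and the base is not nucleophilic.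

Step 12
Reactants: 15 the tri-O-benzyl ether from step 11
Product: 16 1-[2,4,6-trihydroxy-3,5-bis({2,4-dihydroxy-3,3-dimethyl-6-oxo-5-propanoylcyclohexa-1,4-dien-1-yl}methyl)phenyl]butan-1-one (CNP0212485.0)
Conditions: H2 (1 atm), Pd on carbon (10 wt% Pd), EtOAc/MeOH, rt
Reagents that add atoms: none
Why: Hydrogenolysis of the three aryl benzyl ethers; the cross-conjugated enolised triketone rings, the chelated aryl ketone and the C–C methylene bridges should not be reduced under these neutral, low-pressure conditions.

**Compound list**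

1 | phloroglucinol | Oc1cc(O)cc(O)c1 | starting material
2 | butanoyl chloride | CCCC(Cl)=O | starting material
3 | 1-(2,4,6-trihydroxyphenyl)butan-1-one | CCCC(=O)c1c(O)cc(O)cc1O | intermediate
4 | 5-butanoyl-2,4,6-trihydroxybenzene-1,3-dicarbaldehyde | CCCC(=O)c1c(O)c(C=O)c(O)c(C=O)c1O | intermediate
5 | 2,4,6-tris(benzyloxy)-5-butanoylbenzene-1,3-dicarbaldehyde | CCCC(=O)c1c(OCc2ccccc2)c(C=O)c(OCc2ccccc2)c(C=O)c1OCc1ccccc1 | intermediate
6 | 1-[2,4,6-tris(benzyloxy)-3,5-bis(hydroxymethyl)phenyl]butan-1-one | CCCC(=O)c1c(OCc2ccccc2)c(CO)c(OCc2ccccc2)c(CO)c1OCc1ccccc1 | intermediate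
7 | 1-[2,4,6-tris(benzyloxy)-3,5-bis(bromomethyl)phenyl]butan-1-one | CCCC(=O)c1c(OCc2ccccc2)c(CBr)c(OCc2ccccc2)c(CBr)c1OCc1ccccc1 | intermediate
8 | methyl (3R)-3-hydroxypentanoate | CC[C@@H](O)CC(=O)OC | starting material
9 | methyl (3R)-3-[(tert-butyldimethylsilyl)oxy]pentanoate | CC[C@@H](O[Si](C)(C)C(C)(C)C)CC(=O)OC | intermediate
10 | methyl 2,2-dimethyl-3-oxobutanoate | CC(=O)C(C)(C)C(=O)OC | starting material
11 | methyl (7R)-7-[(tert-butyldimethylsilyl)oxy]-2,2-dimethyl-3,5-dioxononanoate | CC[C@@H](O[Si](C)(C)C(C)(C)C)CC(=O)CC(=O)C(C)(C)C(=O)OC | intermediate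
12 | dimethyl 4,4'-{[2,4,6-tris(benzyloxy)-5-butanoyl-1,3-phenylene]bis(methylene)}bis[(7R)-7-(tert-butyldimethylsilyloxy)-2,2-dimethyl-3,5-dioxononanoate], C4/C4' undefined | CCCC(=O)c1c(OCc2ccccc2)c(CC(C(=O)C[C@@H](CC)O[Si](C)(C)C(C)(C)C)C(=O)C(C)(C)C(=O)OC)c(OCc2ccccc2)c(CC(C(=O)C[C@@H](CC)O[Si](C)(C)C(C)(C)C)C(=O)C(C)(C)C(=O)OC)c1OCc1ccccc1 | intermediate
13 | dimethyl 4,4'-{[2,4,6-tris(benzyloxy)-5-butanoyl-1,3-phenylene]bis(methylene)}bis[(7R)-7-hydroxy-2,2-dimethyl-3,5-dioxononanoate], C4/C4' undefined | CCCC(=O)c1c(OCc2ccccc2)c(CC(C(=O)C[C@@H](CC)O)C(=O)C(C)(C)C(=O)OC)c(OCc2ccccc2)c(CC(C(=O)C[C@@H](CC)O)C(=O)C(C)(C)C(=O)OC)c1OCc1ccccc1 | intermediate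
14 | dimethyl 4,4'-{[2,4,6-tris(benzyloxy)-5-butanoyl-1,3-phenylene]bis(methylene)}bis(2,2-dimethyl-3,5,7-trioxononanoate), C4/C4' undefined | CCCC(=O)c1c(OCc2ccccc2)c(CC(C(=O)CC(=O)CC)C(=O)C(C)(C)C(=O)OC)c(OCc2ccccc2)c(CC(C(=O)CC(=O)CC)C(=O)C(C)(C)C(=O)OC)c1OCc1ccccc1 | intermediate
15 | 1-[2,4,6-tris(benzyloxy)-3,5-bis({2,4-dihydroxy-3,3-dimethyl-6-oxo-5-propanoylcyclohexa-1,4-dien-1-yl}methyl)phenyl]butan-1-one | CCCC(=O)c1c(OCc2ccccc2)c(CC2=C(O)C(C)(C)C(O)=C(C(=O)CC)C2=O)c(OCc2ccccc2)c(CC2=C(O)C(C)(C)C(O)=C(C(=O)CC)C2=O)c1OCc1ccccc1 | intermediate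
16 | 1-[2,4,6-trihydroxy-3,5-bis({2,4-dihydroxy-3,3-dimethyl-6-oxo-5-propanoylcyclohexa-1,4-dien-1-yl}methyl)phenyl]butan-1-one | CCCC(=O)c1c(O)c(CC2=C(O)C(C)(C)C(O)=C(C(=O)CC)C2=O)c(O)c(CC2=C(O)C(C)(C)C(O)=C(C(=O)CC)C2=O)c1O | target

**Totals**

Total step count: 12. Longest linear sequence: 10 steps (steps 1–5, then 8–12).

**Steps most likely to fail, with fallbacks**

Step 11. The lithium-chelated enolates may hold C6 away from C1 so that the chain does not fold. Reversible O-lactonisation may stall the reaction, or liberated methoxide may cleave the arm at C3. A slight excess of base could also deprotonate C8 and start an aldol onto C3. Fallback, setting out from 7 and coming back at 15: rings B and C are brought in ready-made. Commercial 1-(2,4,6-trihydroxyphenyl)propan-1-one (CCC(=O)c1c(O)cc(O)cc1O) is methylated twice at one ring carbon (MeI, NaOMe, MeOH), a known dearomatising gem-dimethylation of acylphloroglucinols, to give 3,5-dihydroxy-4,4-dimethyl-2-propanoylcyclohexa-2,5-dien-1-one (propionylfilicinic acid) F1. Two equivalents of F1 are then C-alkylated at the free ring CH by dibromide 7 (K2CO3, acetone) to give 15 directly, so that steps 8–11 are not needed.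

Step 10. The new C6 methylene may be over-oxidised by the periodinane, or the hydroxy diketone may be lost as a cyclic hemiketal or dihydropyranone before it is oxidised. Fallback, setting out from 7 (with 10) and coming back at 14: C7 is carried as a ketal, so that no free hydroxy diketone ever forms. Methyl 3-oxopentanoate (CCC(=O)CC(=O)OC) is ketalised with ethylene glycol (TsOH, toluene, water removal) to methyl 2-(2-ethyl-1,3-dioxolan-2-yl)acetate F2. The lithium enolate of 10 is acylated by F2 as in step 7 to give methyl 6-(2-ethyl-1,3-dioxolan-2-yl)-2,2-dimethyl-3,5-dioxohexanoate F3. F3 is C-benzylated twice by 7 as in step 8 to give dimethyl 4,4'-{[2,4,6-tris(benzyloxy)-5-butanoyl-1,3-phenylene]bis(methylene)}bis[6-(2-ethyl-1,3-dioxolan-2-yl)-2,2-dimethyl-3,5-dioxohexanoate] F4. Brief mild hydrolysis (pyridinium p-toluenesulfonate, wet acetone) then gives 14; the acid must stay weak so that the triketone is not cyclodehydrated to a pyranone.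

Step 8. The activated dibromide may ionise and hydrolyse, O-alkylation may compete, or the reaction may stop after one arm or give oligomers. Fallback, setting out from 5 (with 11) and coming back at 12, so that steps 4 and 5 are dropped: the benzylic carbons are joined at the aldehyde level. Dialdehyde 5 undergoes double Knoevenagel condensation with 11 (piperidinium acetate, toluene, 4 Å sieves) to give dimethyl 4,4'-{[2,4,6-tris(benzyloxy)-5-butanoyl-1,3-phenylene]dimethanylylidene}bis[(7R)-7-(tert-butyldimethylsilyloxy)-2,2-dimethyl-3,5-dioxononanoate] F5, with uncontrolled C=C geometry that is lost in the next operation. The two electron-poor C=C bonds of F5 are reduced by conjugate hydride transfer from diethyl 2,6-dimethyl-1,4-dihydropyridine-3,5-dicarboxylate (toluene, 60 °C) to give 12.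

**Further compounds**

F1 | step 11 | 3,5-dihydroxy-4,4-dimethyl-2-propanoylcyclohexa-2,5-dien-1-one (propionylfilicinic acid) | CCC(=O)C1=C(O)C(C)(C)C(O)=CC1=O
F2 | step 10 | methyl 2-(2-ethyl-1,3-dioxolan-2-yl)acetate | CCC1(CC(=O)OC)OCCO1
F3 | step 10 | methyl 6-(2-ethyl-1,3-dioxolan-2-yl)-2,2-dimethyl-3,5-dioxohexanoate | CCC1(CC(=O)CC(=O)C(C)(C)C(=O)OC)OCCO1
F4 | step 10 | dimethyl 4,4'-{[2,4,6-tris(benzyloxy)-5-butanoyl-1,3-phenylene]bis(methylene)}bis[6-(2-ethyl-1,3-dioxolan-2-yl)-2,2-dimethyl-3,5-dioxohexanoate], C4/C4' undefined | CCCC(=O)c1c(OCc2ccccc2)c(CC(C(=O)CC2(CC)OCCO2)C(=O)C(C)(C)C(=O)OC)c(OCc2ccccc2)c(CC(C(=O)CC2(CC)OCCO2)C(=O)C(C)(C)C(=O)OC)c1OCc1ccccc1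
F5 | step 8 | dimethyl 4,4'-{[2,4,6-tris(benzyloxy)-5-butanoyl-1,3-phenylene]dimethanylylidene}bis[(7R)-7-(tert-butyldimethylsilyloxy)-2,2-dimethyl-3,5-dioxononanoate], C=C geometry undefined | CCCC(=O)c1c(OCc2ccccc2)c(C=C(C(=O)C[C@@H](CC)O[Si](C)(C)C(C)(C)C)C(=O)C(C)(C)C(=O)OC)c(OCc2ccccc2)c(C=C(C(=O)C[C@@H](CC)O[Si](C)(C)C(C)(C)C)C(=O)C(C)(C)C(=O)OC)c1OCc1ccccc1
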